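## Retrosynthetic overview
1. Target 15 comes from hexabenzyl ether 14 by neutral hydrogenolysis as the last step, so the 2S centre is never exposed to acid or base.
2. 14 comes from boronic acid 9 and chromone 13. The C2–C1' bond is made by an enantioselective rhodium 1,4-addition, which sets 2S.
3. 9 comes from bromide 8, and 8 from 2 plus 6 (key step, C5'–C8'' biaryl bond). The array O–C4'=C5'–C8''=C7''–O is 1,4-dioxygenated, so both carbons are enol-type nucleophiles. C5' is therefore inverted: phenol 5 is dearomatised to the masked o-benzoquinone 6, an enolonium/aryl-cation equivalent, and C8 of tri-O-benzylapigenin 2 attacks it.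
4. Ring order: all three flavone rings arrive intact in apigenin 1, and ring B of the flavanone half comes from 3. The pyranone ring of the flavanone half is closed on phloroacetophenone 10 (chromone 13, step 6) and saturated in step 7. No ring is formed after that.

Assumption 1: the 5'–8'' axis (three ortho oxygens, one ortho H) is not a stereo element in the target SMILES and is treated as equilibrating; benzylated intermediates may show rotamers.
Assumption 2: (S)-configured 2,2'-bis(diarylphosphino)biaryl ligands direct aryl transfer to a chromone as they do to cyclohexenone, where the (S)-ligand gives (S)-3-arylcyclohexanone; that spatial sense corresponds to 2S here.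

## Route

Step 1
Reactants: 1 apigenin
Product: 2 5,7-bis(benzyloxy)-2-[4-(benzyloxy)phenyl]-4H-chromen-4-one (tri-O-benzylapigenin)
Conditions: BnBr (4.5 equiv), K2CO3 (6 equiv), DMF, 80 °C, 24 h
Reagents that add atoms: benzyl bromide, BrCc1ccccc1
Why: Williamson etherification, in which the acidic 7- and 4'-OH react first and the hydrogen-bonded 5-OH follows with excess halide and heat; full capping removes every O-nucleophile and leaves C8 as the most accessible nucleophilic ring carbon.

Step 2
Reactants: 3 2-(benzyloxy)-5-bromobenzaldehyde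
Product: 5 2-(benzyloxy)-5-bromophenol, via aryl formate 4 (not isolated)
Conditions: mCPBA (1.3 equiv), CH2Cl2, 40 °C; aq NaHCO3 wash, solvent swap; K2CO3 (0.2 equiv), MeOH, rt
Reagents that add atoms: mCPBA (3-chloroperoxybenzoic acid), O=C(OO)c1cccc(Cl)c1
Why: Baeyer–Villiger oxidation, in which the ortho-alkoxy aryl group migrates in the Criegee intermediate to give the formate, and carbonate-catalysed methanolysis then frees the phenol without touching the C–Br bond or the benzyl ether.

Step 3 (key step)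
Reactants: 5 2-(benzyloxy)-5-bromophenol; 2 tri-O-benzylapigenin
Product: 8 8-[2-(benzyloxy)-5-bromo-3-hydroxyphenyl]-5,7-bis(benzyloxy)-2-[4-(benzyloxy)phenyl]-4H-chromen-4-one, via masked o-benzoquinone 6 (not isolated), via dienol adduct 7 (not isolated)
Conditions: 5, PhI(OAc)2 (1.0 equiv), BnOH (2 equiv), CH2Cl2, 0 °C, 15 min; cold aq NaHCO3 wash, Na2SO4; then 2 (1.5 equiv), BF3·OEt2 (1.0 equiv, kept below the amount of 2), CH2Cl2, −40 to 0 °C
Reagents that add atoms: benzyl alcohol, OCc1ccccc1
Why: Proposed new method: the trivalent iodine reagent dearomatises the 2-alkoxyphenol in the presence of BnOH to ketal 6, which turns C5' (in the arene the nucleophilic alpha-carbon of the C4' enol ether) into the electrophilic delta-terminus of a dienone, i.e. an enolonium/aryl-cation equivalent; bromine blocks the beta-position and shields C2' and C6', so the acid-activated dienone should accept a nucleophile mainly in the 1,6 sense at C5'; C8 of 2 (the site where 5,7-dialkoxyflavones are halogenated, less hindered than C6) attacks in Friedel–Crafts/Michael fashion and loss of BnOH from 7 rearomatises, erasing the transient sp3 centre; BF3 is kept below one equivalent per flavone because the pyrone carbonyl is the strongest Lewis base present and only uncomplexed 2 is nucleophilic; the closest known reaction type is the Lewis-acid-mediated Michael-type arylation and rearomatisation of masked o-benzoquinones by electron-rich arenes such as trimethoxybenzenes.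

Step 4
Reactants: 8 bromobiaryl flavone
Product: 9 [4-(benzyloxy)-3-hydroxy-5-{5,7-bis(benzyloxy)-2-[4-(benzyloxy)phenyl]-4-oxo-4H-chromen-8-yl}phenyl]boronic acid
Conditions: B2(OH)4 (3 equiv), Pd(OAc)2 (5 mol %), XPhos (10 mol %), KOAc (3 equiv), EtOH/THF 1:1, 70 °C
Reagents that add atoms: tetrahydroxydiboron, OB(O)B(O)O
Why: Miyaura borylation, in which zerovalent palladium inserts into the unhindered C–Br bond (H on both flanks) and acetate-assisted transmetallation with the B–B reagent followed by reductive elimination gives the free boronic acid directly; the phenol, benzyl ethers and flavone are inert to KOAc.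

Step 5
Reactants: 10 2',4',6'-trihydroxyacetophenone
Product: 11 1-[2,4-bis(benzyloxy)-6-hydroxyphenyl]ethan-1-one
Conditions: BnBr (2.1 equiv), K2CO3 (2.2 equiv), DMF, 25 to 50 °C
Reagents that add atoms: benzyl bromide, BrCc1ccccc1
Why: Selective Williamson etherification, which stops at the dibenzyl stage because the last OH is locked in a hydrogen bond to the acetyl carbonyl.

Step 6
Reactants: 11 1-[2,4-bis(benzyloxy)-6-hydroxyphenyl]ethan-1-one
Product: 13 5,7-bis(benzyloxy)-4H-chromen-4-one, via enaminone 12 (not isolated)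
Conditions: DMF-DMA (3 equiv), toluene, 100 °C; evaporate; conc. HCl, CH2Cl2, 40 °C; aq NaHCO3 wash
Reagents that add atoms: N,N-dimethylformamide dimethyl acetal, COC(OC)N(C)C
Why: Enaminone chromone synthesis, in which the methyl ketone condenses with the amide acetal and acid then triggers addition of the phenol to the beta-carbon with loss of dimethylamine, closing the pyranone ring.

Step 7
Reactants: 9 biaryl boronic acid; 13 5,7-bis(benzyloxy)-4H-chromen-4-one (1.5 equiv)
Product: 14 (2S)-5,7-bis(benzyloxy)-2-{4-(benzyloxy)-3-hydroxy-5-[5,7-bis(benzyloxy)-2-(4-(benzyloxy)phenyl)-4-oxo-4H-chromen-8-yl]phenyl}-2,3-dihydro-4H-chromen-4-one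
Conditions: [Rh(OH)(cod)]2 (2.5 mol %), (S)-MeO-F12-BIPHEP [(S)-6,6'-dimethoxy-2,2'-bis(bis(3,4,5-trifluorophenyl)phosphino)biphenyl, 5.5 mol %], toluene/H2O 20:1, 30 °C
Reagents that add atoms: none
Why: Hayashi–Miyaura asymmetric 1,4-addition, in which the aryl–rhodium species (monovalent rhodium) formed by base-free transmetallation inserts into C2=C3 of the chromone from the C2 Re face left open by the (S)-bisphosphine, setting 2S, and water protonates the oxa-allyl rhodium; the electron-poor ligand speeds insertion into the electron-rich chromone, and the base-free toluene medium avoids chromone ring opening and retro-oxa-Michael racemisation.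

Step 8
Reactants: 14 (2S)-hexabenzyl ether
Product: 15 (2S)-2-{3,4-dihydroxy-5-[5,7-dihydroxy-2-(4-hydroxyphenyl)-4-oxo-4H-chromen-8-yl]phenyl}-5,7-dihydroxy-2,3-dihydro-4H-chromen-4-one (target, CNP0204144.1)
Conditions: H2 (1 atm), Pd/C (10 wt %), THF/MeOH 1:1, rt, stopped at full conversion; work-up under argon
Reagents that add atoms: none
Why: Catalytic hydrogenolysis cleaves all six O-benzyl bonds under neutral conditions, so the 4'-OH appears only when no acid or base is present and C2 keeps its S configuration; the flavone C2=C3 bond and the chelated ketones are reduced much more slowly than benzyl ethers.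

## Compound list
1 | apigenin | O=c1cc(-c2ccc(O)cc2)oc2cc(O)cc(O)c12 | starting material
2 | 5,7-bis(benzyloxy)-2-[4-(benzyloxy)phenyl]-4H-chromen-4-one | O=c1cc(-c2ccc(OCc3ccccc3)cc2)oc2cc(OCc3ccccc3)cc(OCc3ccccc3)c12 | intermediate
3 | 2-(benzyloxy)-5-bromobenzaldehyde | O=Cc1cc(Br)ccc1OCc1ccccc1 | starting material
4 | 2-(benzyloxy)-5-bromophenyl formate | O=COc1cc(Br)ccc1OCc1ccccc1 | intermediate (not isolated)
5 | 2-(benzyloxy)-5-bromophenol | Oc1cc(Br)ccc1OCc1ccccc1 | intermediate
6 | 6,6-bis(benzyloxy)-3-bromocyclohexa-2,4-dien-1-one | O=C1C=C(Br)C=CC1(OCc1ccccc1)OCc1ccccc1 | intermediate (not isolated)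
7 | 8-[6,6-bis(benzyloxy)-3-bromo-5-hydroxycyclohexa-2,4-dien-1-yl]-5,7-bis(benzyloxy)-2-[4-(benzyloxy)phenyl]-4H-chromen-4-one (racemic at the sp3 CH, lost on aromatisation) | OC1=CC(Br)=CC(c2c(OCc3ccccc3)cc(OCc3ccccc3)c3c(=O)cc(-c4ccc(OCc5ccccc5)cc4)oc23)C1(OCc1ccccc1)OCc1ccccc1 | intermediate (not isolated)
8 | 8-[2-(benzyloxy)-5-bromo-3-hydroxyphenyl]-5,7-bis(benzyloxy)-2-[4-(benzyloxy)phenyl]-4H-chromen-4-one | O=c1cc(-c2ccc(OCc3ccccc3)cc2)oc2c(-c3cc(Br)cc(O)c3OCc3ccccc3)c(OCc3ccccc3)cc(OCc3ccccc3)c12 | intermediate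
9 | [4-(benzyloxy)-3-hydroxy-5-{5,7-bis(benzyloxy)-2-[4-(benzyloxy)phenyl]-4-oxo-4H-chromen-8-yl}phenyl]boronic acid | O=c1cc(-c2ccc(OCc3ccccc3)cc2)oc2c(-c3cc(B(O)O)cc(O)c3OCc3ccccc3)c(OCc3ccccc3)cc(OCc3ccccc3)c12 | intermediate
10 | 2',4',6'-trihydroxyacetophenone | CC(=O)c1c(O)cc(O)cc1O | starting material
11 | 1-[2,4-bis(benzyloxy)-6-hydroxyphenyl]ethan-1-one | CC(=O)c1c(O)cc(OCc2ccccc2)cc1OCc1ccccc1 | intermediate
12 | (E)-1-[2,4-bis(benzyloxy)-6-hydroxyphenyl]-3-(dimethylamino)prop-2-en-1-one | CN(C)/C=C/C(=O)c1c(O)cc(OCc2ccccc2)cc1OCc1ccccc1 | intermediate (not isolated)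
13 | 5,7-bis(benzyloxy)-4H-chromen-4-one | O=c1ccoc2cc(OCc3ccccc3)cc(OCc3ccccc3)c12 | intermediate
14 | (2S)-5,7-bis(benzyloxy)-2-{4-(benzyloxy)-3-hydroxy-5-[5,7-bis(benzyloxy)-2-(4-(benzyloxy)phenyl)-4-oxo-4H-chromen-8-yl]phenyl}-2,3-dihydro-4H-chromen-4-one | O=C1C[C@@H](c2cc(O)c(OCc3ccccc3)c(-c3c(OCc4ccccc4)cc(OCc4ccccc4)c4c(=O)cc(-c5ccc(OCc6ccccc6)cc5)oc34)c2)Oc2cc(OCc3ccccc3)cc(OCc3ccccc3)c21 | intermediate
15 | (2S)-2-{3,4-dihydroxy-5-[5,7-dihydroxy-2-(4-hydroxyphenyl)-4-oxo-4H-chromen-8-yl]phenyl}-5,7-dihydroxy-2,3-dihydro-4H-chromen-4-one | O=C1C[C@@H](c2cc(O)c(O)c(-c3c(O)cc(O)c4c(=O)cc(-c5ccc(O)cc5)oc34)c2)Oc2cc(O)cc(O)c21 | target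

## Count and risks
Total steps: 8. Longest linear sequence: 5 (steps 2, 3, 4, 7, 8; the line from 1 through steps 1, 3, 4, 7, 8 is equally long).

**Step 3 (highest risk).**
- The flavone may be too weak a nucleophile once part of it is tied up by BF3.
- Residual BnOH can add as an O-nucleophile.
- Attack at C6 of the flavone, ipso attack at C–Br, or Diels–Alder dimerisation of 6 can compete.

The fallback keeps the same polarity-reversed electrophile but moves the coupling to an earlier stage of the flavone half. It sets out from 5 (oxidised to 6 as before) and 11. Compound 11 has a far less basic carbonyl and is normally substituted ortho to its free OH. It is arylated by 6 under BF3·OEt2 to give 1-{3-[2-(benzyloxy)-5-bromo-3-hydroxyphenyl]-4,6-bis(benzyloxy)-2-hydroxyphenyl}ethan-1-one F1. Claisen–Schmidt condensation with 4-(benzyloxy)benzaldehyde (KOH, EtOH/THF) gives the (E)-2'-hydroxychalcone F2. Oxidative cyclisation with catalytic I2 in DMSO at 120 °C closes the pyrone through the only free OH of that ring. This places the aryl group at C8, and the route is rejoined at 8.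

**Step 7.**
- The large, electron-rich boronic acid may protodeboronate faster than it adds to the deactivated 5,7-dialkoxychromone.
- The ee may fall short.

The fallback abandons conjugate arylation in favour of chalcone cyclisation followed by kinetic resolution. It sets out from 8 and 11. Reductive carbonylation of 8 (Pd(OAc)2, di(1-adamantyl)-n-butylphosphine, CO/H2, TMEDA, toluene, 100 °C) gives the biaryl benzaldehyde F3. Condensation with 11 (KOH, EtOH/THF) gives the 2'-hydroxychalcone F4. NaOAc in refluxing EtOH closes it to the racemic flavanone F5. Asymmetric transfer hydrogenation with RuCl(p-cymene)[(R,R)-TsDPEN] and HCO2H/Et3N in EtOAc, taken to about 50 % conversion, reduces the 2R enantiomer to the cis-(2R,4R)-flavan-4-ol F6. The 2S ketone is left behind, is separated by chromatography, and is 14.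

**Step 8.**
- There are six benzyl ethers, and the partly deprotected intermediates are poorly soluble.
- Three sites can be over-reduced: the flavone C2=C3 bond, the C4 ketone and the benzylic C2–O1 bond.

The fallback replaces reductive cleavage by Lewis-acid debenzylation with a cation scavenger. It sets out from 14, uses BCl3 (12 equiv) and pentamethylbenzene (18 equiv) in CH2Cl2 at −78 °C with a MeOH quench at that temperature, and arrives directly at 15. No new compound is made on the way (F0).

## Further compounds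
F1 | step 3 | 1-{3-[2-(benzyloxy)-5-bromo-3-hydroxyphenyl]-4,6-bis(benzyloxy)-2-hydroxyphenyl}ethan-1-one | CC(=O)c1c(O)c(-c2cc(Br)cc(O)c2OCc2ccccc2)c(OCc2ccccc2)cc1OCc1ccccc1
F2 | step 3 | (E)-1-{3-[2-(benzyloxy)-5-bromo-3-hydroxyphenyl]-4,6-bis(benzyloxy)-2-hydroxyphenyl}-3-[4-(benzyloxy)phenyl]prop-2-en-1-one | O=C(/C=C/c1ccc(OCc2ccccc2)cc1)c1c(O)c(-c2cc(Br)cc(O)c2OCc2ccccc2)c(OCc2ccccc2)cc1OCc1ccccc1
F3 | step 7 | 4-(benzyloxy)-3-hydroxy-5-{5,7-bis(benzyloxy)-2-[4-(benzyloxy)phenyl]-4-oxo-4H-chromen-8-yl}benzaldehyde | O=Cc1cc(O)c(OCc2ccccc2)c(-c2c(OCc3ccccc3)cc(OCc3ccccc3)c3c(=O)cc(-c4ccc(OCc5ccccc5)cc4)oc23)c1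
F4 | step 7 | (E)-1-[2,4-bis(benzyloxy)-6-hydroxyphenyl]-3-[4-(benzyloxy)-3-hydroxy-5-{5,7-bis(benzyloxy)-2-[4-(benzyloxy)phenyl]-4-oxo-4H-chromen-8-yl}phenyl]prop-2-en-1-one | O=C(/C=C/c1cc(O)c(OCc2ccccc2)c(-c2c(OCc3ccccc3)cc(OCc3ccccc3)c3c(=O)cc(-c4ccc(OCc5ccccc5)cc4)oc23)c1)c1c(O)cc(OCc2ccccc2)cc1OCc1ccccc1
F5 | step 7 | racemic form of 14 | O=C1CC(c2cc(O)c(OCc3ccccc3)c(-c3c(OCc4ccccc4)cc(OCc4ccccc4)c4c(=O)cc(-c5ccc(OCc6ccccc6)cc5)oc34)c2)Oc2cc(OCc3ccccc3)cc(OCc3ccccc3)c21
F6 | step 7 | cis-(2R,4R)-flavan-4-ol from the 2R enantiomer of F5 | O[C@@H]1C[C@H](c2cc(O)c(OCc3ccccc3)c(-c3c(OCc4ccccc4)cc(OCc4ccccc4)c4c(=O)cc(-c5ccc(OCc6ccccc6)cc5)oc34)c2)Oc2cc(OCc3ccccc3)cc(OCc3ccccc3)c21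
F0 | step 8 | none | none
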